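**Retrosynthetic overview**
1. The target is a (−)-epicatechin core (rings A, C, B; 2R,3R) whose ring A carbon C8 carries a CH2 that ends on ring D, an (S)-2-methylbutanoyl methylphloroglucinol monomethyl ether. The one strategic cut is the CH2–ring D bond.
2. Enabling feature: the only hydrogen-bearing carbon of ring D lies between its two C–OH carbons, so ring D is the enol of a cyclic 1,3-diketone (vinylogous to the acyl C=O). It is a carbon nucleophile that can afterwards expel a leaving group as an o-quinone methide. The bridge carbon sits on C8 of ring A between O7 and O1 and can be carried there one oxidation level up, as CHO.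
3. Key step: amine-catalysed condensation of the C8 aldehyde with unprotected ring D, o-quinone methide formation in the flask, and hydride transfer from a Hantzsch ester. This gives the C–C bond, the CH2 oxidation level and the whole carbon skeleton in one operation.
4. Aldehyde half: (−)-epicatechin, per-O-benzylation, C8 bromination, Br/Li exchange and DMF. Ring D half: 2-methylphloroglucinol plus (S)-2-methylbutanoyl chloride (Friedel–Crafts), 4,6-di-O-benzylation, 2-O-methylation, hydrogenolysis.
5. No ring is built: rings A, B and C are bought with (−)-epicatechin and ring D with 2-methylphloroglucinol. The last step is hydrogenolysis of five benzyl ethers.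

Key step: step 9

Assumption: the SMILES is read as (2R,3R) in the flavan (2,3-cis, the (−)-epicatechin configuration) and (S) in the 2-methylbutanoyl group; the C8 selectivity of bromination known for O-benzylated flavan-3-ols is taken to hold for the penta-benzyl ether 2.

**Route**

Step 1
Reactants: 1 (−)-epicatechin
Product: 2 penta-O-benzyl-(−)-epicatechin
Conditions: NaH (6.5 equiv), BnBr (6 equiv), n-Bu4NI (cat.), DMF, −20 °C → rt
Reagents that add atoms: benzyl bromide, BrCc1ccccc1
Why: Williamson etherification of the four phenoxides and then of the C3 alkoxide; the phenols are capped at low temperature before base can open ring C at C2, so both stereocentres should stay untouched.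

Step 2
Reactants: 2 penta-O-benzyl-(−)-epicatechin
Product: 3 8-bromo-penta-O-benzyl-(−)-epicatechin
Conditions: NBS (1.05 equiv), CH2Cl2, −78 °C → rt
Reagents that add atoms: N-bromosuccinimide, O=C1CCC(=O)N1Br
Why: Electrophilic aromatic bromination of ring A, which in O-alkylated flavan-3-ols goes to C8 (between O7 and the tied-back pyran O1) and not to C6 (between two benzyloxy groups).

Step 3
Reactants: 3 8-bromo-penta-O-benzyl-(−)-epicatechin
Product: 5 penta-O-benzyl-(−)-epicatechin-8-carbaldehyde, via 8-lithio arene 4 (not isolated)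
Conditions: n-BuLi (1.1 equiv), THF, −78 °C, 20 min; DMF (4 equiv), −78 → 0 °C; aq. NH4Cl
Reagents that add atoms: N,N-dimethylformamide, CN(C)C=O
Why: Bromine–lithium exchange and Bouveault-type formylation of the aryllithium; at −78 °C the 8-lithio species with O-benzyl neighbours should live long enough to be trapped.

Step 4
Reactants: 6 (S)-2-methylbutanoic acid
Product: 7 (S)-2-methylbutanoyl chloride
Conditions: (COCl)2 (1.2 equiv), DMF (cat.), CH2Cl2, 0 °C → rt; volatiles removed below rt
Reagents that add atoms: oxalyl chloride, ClC(=O)C(Cl)=O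
Why: Acyl chloride formation through the Vilsmeier-type chloroiminium catalyst at or below room temperature, where the α-stereocentre is not enolized.

Step 5
Reactants: 7 (S)-2-methylbutanoyl chloride; 8 2-methylphloroglucinol
Product: 9 (2S)-2-methyl-1-(2,4,6-trihydroxy-3-methylphenyl)butan-1-one
Conditions: AlCl3 (3.5 equiv), PhNO2/CH2Cl2, 0 °C → rt; ice, 1 M HCl
Reagents that add atoms: none
Why: Friedel–Crafts C-acylation; the two free ring positions of 8 are equivalent, so only one regioisomer can form, and the low temperature should keep the acylium ion from racemizing through a ketene (enantiomeric purity to be checked here by chiral HPLC).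

Step 6
Reactants: 9 (2S)-2-methyl-1-(2,4,6-trihydroxy-3-methylphenyl)butan-1-one
Product: 10 (2S)-1-[4,6-bis(benzyloxy)-2-hydroxy-3-methylphenyl]-2-methylbutan-1-one
Conditions: BnBr (2.05 equiv), K2CO3 (2.2 equiv), acetone, 40 °C
Reagents that add atoms: benzyl bromide, BrCc1ccccc1
Why: Selective Williamson benzylation: the para OH (not hydrogen-bonded, most acidic) reacts first, then the less hindered ortho OH next to the ring CH, while the OH wedged between the methyl and the acyl group stays as the chelated phenol.

Step 7
Reactants: 10 (2S)-1-[4,6-bis(benzyloxy)-2-hydroxy-3-methylphenyl]-2-methylbutan-1-one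
Product: 11 (2S)-1-[4,6-bis(benzyloxy)-2-methoxy-3-methylphenyl]-2-methylbutan-1-one
Conditions: MeI (3 equiv), K2CO3 (2 equiv), DMF, 40 °C
Reagents that add atoms: iodomethane, CI
Why: O-methylation (Williamson) of the last, hydrogen-bonded phenol under mild carbonate conditions; the twisted 2,6-disubstituted aryl ketone is a poor carbon acid, so the α-stereocentre should survive.

Step 8
Reactants: 11 (2S)-1-[4,6-bis(benzyloxy)-2-methoxy-3-methylphenyl]-2-methylbutan-1-one
Product: 12 (2S)-1-(4,6-dihydroxy-2-methoxy-3-methylphenyl)-2-methylbutan-1-one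
Conditions: H2 (1 atm), 10% Pd/C, EtOAc/MeOH, rt
Reagents that add atoms: none
Why: Catalytic hydrogenolysis of the two aryl benzyl ethers; the hindered, electron-rich aryl ketone and the methyl ether are inert under these neutral conditions.

Step 9
Reactants: 5 penta-O-benzyl-(−)-epicatechin-8-carbaldehyde; 12 (2S)-1-(4,6-dihydroxy-2-methoxy-3-methylphenyl)-2-methylbutan-1-one
Product: 14 penta-O-benzyl ether of the target, via o-quinone methide 13 (not isolated)
Conditions: 12 (1.2 equiv), L-proline (20 mol%), diethyl 2,6-dimethyl-1,4-dihydropyridine-3,5-dicarboxylate (Hantzsch ester, 1.3 equiv), 4 Å MS, CH2Cl2/EtOH (1:1), 40 °C, Ar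
Reagents that add atoms: none
Why: Proposed new method: L-proline should condense with the C8 aldehyde of 5 to an iminium ion, the only hydrogen-bearing carbon of ring D in 12 (C5, between the C4–OH and C6–OH carbons, the α-carbon of a masked cyclic 1,3-diketone) adds to it in a Mannich-type step, loss of proline across the new C–C bond with the help of a flanking OH gives the o-quinone methide 13, and the Hantzsch ester then transfers hydride to the exocyclic carbon of 13, which rearomatizes ring D and leaves the CH2 bridge. The closest known reaction type is the amine-catalysed three-component reductive alkylation (Knoevenagel condensation, then transfer hydrogenation of the alkylidene) of cyclic 1,3-diketones, 4-hydroxycoumarins and 2-hydroxy-1,4-naphthoquinone with aromatic aldehydes; acylphloroglucinols condense with aldehydes in the same Knoevenagel sense, but neither they nor 2,6-dioxygenated benzaldehydes of this size have been used in the reductive version. No ring is closed and no stereocentre is formed, since the bridging carbon ends as CH2; the three existing stereocentres lie away from the reacting atoms and meet only a weak acid–base pair at 40 °C. The selectivity needed is C–C bond formation at one site only: ring D has a single free carbon, O-attack on the iminium ion is reversible, the aldehyde has no α-hydrogen, the per-O-benzylated ring A is not nucleophilic enough to compete without strong acid, addition of a second molecule of 12 to the crowded 13 is reversible, and the Hantzsch ester reduces the electron-poor exocyclic C=C of 13 but not the aldehyde.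

Step 10
Reactants: 14 penta-O-benzyl ether of the target
Product: 15 target, (2S)-1-[3-{[(2R,3R)-2-(3,4-dihydroxyphenyl)-3,5,7-trihydroxychroman-8-yl]methyl}-2,4-dihydroxy-6-methoxy-5-methylphenyl]-2-methylbutan-1-one
Conditions: H2 (1 atm), Pd(OH)2/C (20 wt%), THF/MeOH (1:1), rt
Reagents that add atoms: none
Why: Catalytic hydrogenolysis of the four aryl benzyl ethers and the C3 alkyl benzyl ether under neutral conditions, which should leave the diarylmethane, the chelated ketone and the C2–O1 bond intact, so no stereocentre is touched.

**Compound list**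
1 | (−)-epicatechin, (2R,3R)-2-(3,4-dihydroxyphenyl)chromane-3,5,7-triol | c1c(O)cc(O)c2c1O[C@H](c1ccc(O)c(O)c1)[C@H](O)C2 | starting material
2 | penta-O-benzyl-(−)-epicatechin, (2R,3R)-3,5,7-tris(benzyloxy)-2-[3,4-bis(benzyloxy)phenyl]chromane | c1c(OCc2ccccc2)cc(OCc2ccccc2)c2c1O[C@H](c1ccc(OCc3ccccc3)c(OCc3ccccc3)c1)[C@H](OCc1ccccc1)C2 | intermediate
3 | (2R,3R)-8-bromo-3,5,7-tris(benzyloxy)-2-[3,4-bis(benzyloxy)phenyl]chromane | Brc1c(OCc2ccccc2)cc(OCc2ccccc2)c2c1O[C@H](c1ccc(OCc3ccccc3)c(OCc3ccccc3)c1)[C@H](OCc1ccccc1)C2 | intermediate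
4 | (2R,3R)-8-lithio-3,5,7-tris(benzyloxy)-2-[3,4-bis(benzyloxy)phenyl]chromane | [Li]c1c(OCc2ccccc2)cc(OCc2ccccc2)c2c1O[C@H](c1ccc(OCc3ccccc3)c(OCc3ccccc3)c1)[C@H](OCc1ccccc1)C2 | intermediate (not isolated)
5 | (2R,3R)-3,5,7-tris(benzyloxy)-2-[3,4-bis(benzyloxy)phenyl]chromane-8-carbaldehyde | O=Cc1c(OCc2ccccc2)cc(OCc2ccccc2)c2c1O[C@H](c1ccc(OCc3ccccc3)c(OCc3ccccc3)c1)[C@H](OCc1ccccc1)C2 | intermediate
6 | (S)-2-methylbutanoic acid | CC[C@H](C)C(=O)O | starting material
7 | (S)-2-methylbutanoyl chloride | CC[C@H](C)C(=O)Cl | intermediate
8 | 2-methylphloroglucinol, 2-methylbenzene-1,3,5-triol | Cc1c(O)cc(O)cc1O | starting material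
9 | (2S)-2-methyl-1-(2,4,6-trihydroxy-3-methylphenyl)butan-1-one | CC[C@H](C)C(=O)c1c(O)cc(O)c(C)c1O | intermediate
10 | (2S)-1-[4,6-bis(benzyloxy)-2-hydroxy-3-methylphenyl]-2-methylbutan-1-one | CC[C@H](C)C(=O)c1c(OCc2ccccc2)cc(OCc2ccccc2)c(C)c1O | intermediate
11 | (2S)-1-[4,6-bis(benzyloxy)-2-methoxy-3-methylphenyl]-2-methylbutan-1-one | CC[C@H](C)C(=O)c1c(OCc2ccccc2)cc(OCc2ccccc2)c(C)c1OC | intermediate
12 | (2S)-1-(4,6-dihydroxy-2-methoxy-3-methylphenyl)-2-methylbutan-1-one | CC[C@H](C)C(=O)c1c(O)cc(O)c(C)c1OC | intermediate
13 | ring D o-quinone methide, 6-(arylmethylidene)-5-hydroxy-3-methoxy-2-methyl-4-[(2S)-2-methylbutanoyl]cyclohexa-2,4-dien-1-one, aryl = (2R,3R)-3,5,7-tris(benzyloxy)-2-[3,4-bis(benzyloxy)phenyl]chroman-8-yl | CC[C@H](C)C(=O)C1=C(O)C(=Cc2c(OCc3ccccc3)cc(OCc3ccccc3)c3c2O[C@H](c2ccc(OCc4ccccc4)c(OCc4ccccc4)c2)[C@H](OCc2ccccc2)C3)C(=O)C(C)=C1OC | intermediate (not isolated)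
14 | (2S)-1-[3-({(2R,3R)-3,5,7-tris(benzyloxy)-2-[3,4-bis(benzyloxy)phenyl]chroman-8-yl}methyl)-2,4-dihydroxy-6-methoxy-5-methylphenyl]-2-methylbutan-1-one | CC[C@H](C)C(=O)c1c(O)c(Cc2c(OCc3ccccc3)cc(OCc3ccccc3)c3c2O[C@H](c2ccc(OCc4ccccc4)c(OCc4ccccc4)c2)[C@H](OCc2ccccc2)C3)c(O)c(C)c1OC | intermediate
15 | (2S)-1-[3-{[(2R,3R)-2-(3,4-dihydroxyphenyl)-3,5,7-trihydroxychroman-8-yl]methyl}-2,4-dihydroxy-6-methoxy-5-methylphenyl]-2-methylbutan-1-one | CC[C@H](C)C(=O)c1c(O)c(Cc2c(O)cc(O)c3c2O[C@H](c2ccc(O)c(O)c2)[C@H](O)C3)c(O)c(C)c1OC | target

**Step count and risks**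
Total step count: 10. Longest linear sequence: 7 steps (steps 4, 5, 6, 7, 8, 9, 10).

Steps most likely to fail:

1. Step 9 (proposed new method). The condensation may stall at the hindered, electron-rich aldehyde, with iminium formation or C–C bond formation too slow, so that no o-quinone methide is there for the hydride transfer. The fallback sets out from 5 and uses known chemistry. The aldehyde would be reduced with NaBH4 (THF/MeOH, 0 °C) to [(2R,3R)-3,5,7-tris(benzyloxy)-2-[3,4-bis(benzyloxy)phenyl]chroman-8-yl]methanol F1. F1 would then be added slowly to 12 (3 equiv) and Sc(OTf)3 (5 mol%) in CH2Cl2/MeNO2 at −20 °C. Ionization gives a benzylic cation stabilized by O7, O1 and O5 of ring A, which alkylates the free carbon of ring D (acid-catalysed dehydrative Friedel–Crafts benzylation). Any O-benzylated material re-ionizes and is funnelled to the C-linked product, and the excess of 12 holds back self-condensation. The fallback comes back to the route at 14.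

2. Step 6. Site selectivity between the two ortho hydroxyls may be lost, together with over-benzylation or C-benzylation at the free ring carbon. The fallback sets out from 9 and reverses the logic. Exhaustive benzylation (BnBr 4 equiv, K2CO3, DMF, 60 °C) would give (2S)-2-methyl-1-[2,4,6-tris(benzyloxy)-3-methylphenyl]butan-1-one F2. One ortho benzyl ether would then be removed by chelation-controlled cleavage with MgBr2·OEt2 (toluene/Et2O, rt → 40 °C). The magnesium bound to the ketone oxygen reaches only the two ortho ethers, and the ether pushed out of the ring plane by the neighbouring methyl and the acyl group is the more basic and more strained one. The para ether is not touched, and the regiochemistry would be checked by NOE. The fallback comes back to the route at 10.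

3. Step 3. The 8-aryllithium may abstract a benzylic hydrogen from the neighbouring O7 benzyl group (followed by Wittig rearrangement) or be protonated before it meets DMF. The fallback sets out from 3 and avoids the organolithium. Suzuki–Miyaura coupling with potassium vinyltrifluoroborate (Pd(OAc)2, SPhos, K2CO3, toluene/H2O, 90 °C) would give (2R,3R)-3,5,7-tris(benzyloxy)-2-[3,4-bis(benzyloxy)phenyl]-8-vinylchromane F3. Lemieux–Johnson cleavage of the vinyl group (OsO4 cat., NaIO4, 2,6-lutidine, dioxane/H2O, rt) would then give the aldehyde. The fallback comes back to the route at 5.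

Further compounds
F1 | step 9 | [(2R,3R)-3,5,7-tris(benzyloxy)-2-[3,4-bis(benzyloxy)phenyl]chroman-8-yl]methanol | OCc1c(OCc2ccccc2)cc(OCc2ccccc2)c2c1O[C@H](c1ccc(OCc3ccccc3)c(OCc3ccccc3)c1)[C@H](OCc1ccccc1)C2
F2 | step 6 | (2S)-2-methyl-1-[2,4,6-tris(benzyloxy)-3-methylphenyl]butan-1-one | CC[C@H](C)C(=O)c1c(OCc2ccccc2)cc(OCc2ccccc2)c(C)c1OCc1ccccc1
F3 | step 3 | (2R,3R)-3,5,7-tris(benzyloxy)-2-[3,4-bis(benzyloxy)phenyl]-8-vinylchromane | C=Cc1c(OCc2ccccc2)cc(OCc2ccccc2)c2c1O[C@H](c1ccc(OCc3ccccc3)c(OCc3ccccc3)c1)[C@H](OCc1ccccc1)C2
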